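The readings are calculated with made-up constants; scatter was added.

Of the starting material charged to the teal flask, 57.5% is in neither target nor isomer of the product at 30.0 h, so I follow the ratio c_isomer/c_target rather than the yields.

| flask | starting material | protic impurity | remark | time |
|---|---|---|---|---|
| teal | 10 mM | 3 mM | the very flask that is asked about, followed so far |  |
| blue | 10 mM | 4.5 mM | run made earlier |  |
| flask | 10 mM | 3.00 mM |  | 3.0 d |

- teal (time / h: target / %, isomer of the product / %): 4.00: 16.4, 3.1; 10.0: 24.8, 5.0; 20.0: 28.7, 10.7; 30.0: 27.3, 15.2
- blue (time / d: target / %, isomer of the product / %): 0.250: 17.0, 4.1; 0.500: 21.2, 6.8; 1.25: 23.0, 12.8; 3.00: 13.3, 14.0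

(each reading ± 1 percentage point)

- share of target in target plus isomer of the product at 30 min
- share of target in target plus isomer of the product at 6.0 h
- share of target in target plus isomer of the product at 3.0 d

- the numbers in the tables scatter with a standard deviation of 1 percentage point

That ratio reads 0.557 in teal at 30.0 h and 0.557 in blue at 1.25 d, although blue was charged with more protic impurity, so the two runs may be pooled.

Two of us dispute where the ratio starts. The first holds that the rate of the isomer follows c_starting material from the first moment, as the rate of the target does, so the ratio has a floor at zero time, and he points to the teal ratios 0.189 at 4.00 h and 0.202 at 10.0 h. The second holds that the order is set by a concentration that is zero at the charge, so the ratio starts from nothing and grows with time; she answers that the reading 3.1% carries a scatter of 1 point, so the teal ratio at 4.00 h is too loose to show a floor.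

I side with her and average the ratio divided by time over the four earliest readings of both runs, which gives 0.0336 h⁻¹, the ratio clock, the growth of the ratio per unit time near the start. A share of 1/(1 + clock × time) then gives me 98.3% at 30 min and 83.2% at 6.0 h. By 3.00 d blue's ratio per time has sunk to 0.0146 h⁻¹, so for the latest time I carry blue's share, 48.7%, across to teal.

The forecast, on the first view that “the isomer is partly formed in parallel rather than only from the target”, says 87%, 83% and 51%.

The flask gives 98.4%, 85.0% and 49.0%.

    target → over-reaction product (k = 4.86 × 10⁻⁶ s⁻¹)
    other conformer ⇌ third conformer (K = 1.35, k = 6.40 × 10⁻⁶ s⁻¹)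
    starting material + protic impurity → quenched substrate (k = 0.0103 M⁻¹ s⁻¹)
    starting material ⇌ other conformer (K = 1.07, k = 3.61 × 10⁻⁵ s⁻¹)
    starting material → decomposition product (k = 1.29 × 10⁻⁸ s⁻¹)
    third conformer → third product (k = 3.81 × 10⁻⁵ s⁻¹)
    other conformer → isomer of the product (k = 8.86 × 10⁻⁶ s⁻¹)
    starting material → target (k = 1.75 × 10⁻⁵ s⁻¹)

The concentration that starts at zero is c_other conformer, from which the isomer is made; from 6.0 h on, the first view stands within its margin. Read back from the flask, the clock at 30 min is 0.0329 h⁻¹ beside my 0.0336 h⁻¹. Target is made 4.64 times faster than it is used up at 0.292 d, but at 3.00 d that quotient is 0.0903. The neighbour flask with 2.5 mM of starting material, a quarter of the charge, keeps the clock's early reading: its share at 30 min is 98.4%, beside the reckoned 98.3%, and at 6.0 h it is 84.7%.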